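## The problem

Target 28 is a 10αH‑eremophilane: a trans‑fused decalin with cis‑vicinal methyls C15 (on C4) and C14 (on the quaternary C5), a β‑isopropenyl group on C7, an α‑angelate on C8, a ketone at C9 and an α‑acetate on C1 (eremophilane numbering; β is the face of C14). Of the six ring stereocentres only C5 is a dependable control element: once the framework is flat or trans‑fused its axial methyl screens the β face of both rings, so hydrogen can be delivered to C4 and C10 and oxygen to C1 from the α face. Ring B is the awkward part: in the trans‑decalin chair the 7β‑isopropenyl group is axial and syn to C14 and the 8α‑ester is axial as well, so 28 is very probably less stable than its C10 epimer, and C10 is α to the ketone. The ring fusion therefore has to be set by a stereospecific, kinetically controlled step, the C9 carbonyl has to stay masked until the end, and the 7β/8α pair has to be made against the steric bias, for which a trans‑diaxial epoxide opening is the natural tool. The fragile groups are the β‑acetoxy ketone (E1cB loss of acetate), the α‑acyloxy ketone, the angelate (Z to E isomerisation by base, nucleophiles or heat) and the isopropenyl group, which rules out hydrogenation and hydroboration once it is present. What opens the molecule to an arene‑based route is ring B: an oxidised C8–C9 unit flanked by the ring‑fusion carbon C10 and the quaternary C5 is what the keto‑ketal bridge of an o‑quinone monoketal cycloadduct becomes after a [3,3] shift, and C14 and C15 then map onto the two methyls of 3,4‑dimethylanisole 1.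

## Retrosynthesis

**28 to 27 (C9=O).** The last operation is unmasking of the C9 carbonyl from dimethyl ketal 27. Cutting here, and not at one of the esters, keeps C10 locked through every basic step and postpones the β‑acetoxy ketone until no base remains in the route. The ketal is free of charge, since it is the one made in the dearomatisation. The forward step must ionise a ketal deactivated by the neighbouring ester without enolising the product; loss of the axial methoxy group relieves 1,3‑diaxial strain, which should help.

**27 to 25 through 26 (two acyl C–O bonds).** The angelate is removed first (27 from mono‑acetate 26), then the acetate (26 from diol 25). The order follows accessibility, equatorial O1 against an axial O8 wedged between C9 and C7, and it exposes the (Z)‑ester to a single further step. Diol 25 has no base‑ or nucleophile‑sensitive group left.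

**25 to 21 through 23 and 22 (C7–C11 and C8–O).** The C7–C11 bond and the C8–O bond are cut together, back through alkynyl diol 23 and α‑epoxide 22 to alkene 21. A cut at C7–C11 alone, by enolate or conjugate‑addition chemistry next to a C8 or C9 carbonyl, would ask a reagent to approach C7 on the β face, syn to C14, and the 7α epimer would be expected. Anti opening of the 7α,8α‑epoxide reverses the bias: the diaxial rule forces the nucleophile onto C7β and leaves O8 α. The nucleophile is reduced to a two‑carbon rod (ethynyl) because it must pass two axial groups; C13 is added afterwards by syn methyl‑metalation of the alkyne. Alkene 21 has no stereocentre in ring B.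

**21 to 18 through 20 (C1–O and C10–H).** Both bonds are cut at once as a syn addition to a C1=C10 alkene from the α face, leading from hydroxy triflate 20 back to diene 18. The neighbouring cut, heteroatom conjugate addition to a 1(10)‑en‑9‑one with protonation at C10, leaves the ring fusion to an enolate protonation that is expected to return the cis isomer. Hydroboration delivers the C10 hydrogen as hydride, cis to the new C–O bond and trans to C14, which is the 1α,10α pattern of 28. It needs C9 to be sp3 (the ketal) and ring B to hold no second reactive alkene. The C7=C8 bond is therefore stored as the electron‑poor enol triflate of the C8 ketone and released afterwards by reduction (20 to 21). The arene‑derived C8 oxygen leaves with the triflate and returns from the epoxide.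

**18 to 15 through 17 (C1=C10 unsaturation).** Triflate 18 is the enolate derivative of ketone 17, which can enolise only toward C7. An alkene next to a ketal carbon cannot come from enone chemistry, so 17 is traced to α‑methoxy enone 15 by an oxidative re‑addition of the alcohol across the enol ether: selenium on C10, methoxy on C9, then syn elimination, which can only run toward C1. This is simpler than a detour through a free C9 ketone, which would force C8 and C9 to be differentiated twice.

**15 to 12 through 14 (C4–H; the cis fusion is erased).** C4 is cut as the hydrogenation product of diene 14. Hydrogenating cis‑fused 12 directly was the alternative; there both faces of C3=C4 are encumbered (β by the adjacent methyl, α by the folded ring B) and the result would depend on the reacting cis‑decalin conformer. In 14, obtained from 12 by eliminating one methoxy group toward C10, C10 is trigonal, ring A is held as in a Δ5‑steroid and only the α face is open. The same elimination removes the cis ring fusion that the key step cannot avoid.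

**12 to 10 (C5–C6 bond, ring B; key step).** Ring B is opened at C5–C6 with re‑formation of the C3–C8 bond, the retron of an anionic oxy‑Cope rearrangement, giving bicyclo[2.2.2]octenol 10. No other cut builds the quaternary C5, all ring‑B carbons and the oxidised C8–C9 unit in one step. The forward reaction needs the vinyl group syn to the dimethylated alkene bridge and one enantiomer of the bicycle.

**10 to 8 and 9; 8 to 7; 7 to 4 and 5 through 6; 4 to 1.** Carbinol 10 comes from ketone 8 and vinylmagnesium bromide 9 (C7–C8 bond). Ketone 8 is the desulfurised Diels–Alder adduct 7 of masked o‑benzoquinone 6 with vinyl sulfoxide 5, which acts as a chiral ethylene equivalent. Dienone 6 arises by oxidative dearomatisation of guaiacol 4, and 4 by ortho‑hydroxylation of anisole 1. Each of these cuts removes one ring or one C–C bond and ends at bought materials (1, 5, 9).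

## Roads not taken

Alternative 1: The cut runs through ring A. An intramolecular de Mayo photocycloaddition of a chelated formyl‑ketone enol onto a tethered trisubstituted alkene forms C10–C5 and C7–C6, and retro‑aldol opening of the cyclobutanol gives keto aldehyde A1; aldol condensation would then close ring B as a 7‑en‑9‑one. Merits: the quaternary C5 and the cis C4/C5 methyls come from one event on an acyclic precursor whose single stereocentre can be taken from the chiral pool, so the absolute configuration is secure. A1 also has C9 at the ketone level with a C7–C8 alkene within reach, a ring‑B array that the chosen route needs six steps (12 to 21) to reach. Weak points: regiochemistry (straight against crossed) and facial selectivity rest on a flexible tether with one remote methyl; the step needs dilute UV irradiation; A1 has no oxygen at C1 or C8, and its C10 is epimerisable, so the trans fusion and the C1 oxygen would still require trigonalising C10. Comparison: in absolute stereocontrol this road is the better one. The chosen plan sets against it that all ring carbons, C14, C15 and a masked C9 carbonyl are assembled thermally in five steps from arene 1, and that its ketal at C9 lets the C1=C10 alkene be hydroborated, which the free ketone derived from A1 would not.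

Alternative 2: The cut is C3–C4 and C5–C10 of ring A. A protonated chiral oxazaborolidine catalyses the Diels–Alder reaction of an (E)‑α‑methyl enal with a silyloxymethyl diene to give aldehyde A2. Merits: C4, C5 and C10 are set in one catalytic enantioselective step of predictable sense, and the alkene of A2 lies at C1–C2, a direct handle for the C1 oxygen. On both counts this road is better than the chosen one, which depends on a stoichiometric sulfoxide of untested facial bias and spends four steps (14 to 20) on placing oxygen at C1. Weak points: α,β‑disubstituted enals are poor dienophiles toward an acyclic monosubstituted diene; the endo adduct carries its two carbon appendages cis, so the fusion would again be cis and hard to correct without a carbonyl at C9; and ring B must be built bond by bond (C6–C7, C7–C8, C8–C9, both oxygens, the C7 branch). The chosen plan sets against it that ring B, its C9 oxygen and a C8 carbonyl handle all arrive in the key step.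

Alternative 3: The cut is exocyclic, C4–C15 and C5–C6. A chiral copper–phosphoramidite catalyst adds a methyl–aluminium reagent to a 2‑methylcycloalkenone and the aluminium enolate is allylated to give ketone A3 with the methyls cis. Merits: two contiguous stereocentres, one quaternary, from a commodity enone in one catalytic operation, shorter and freer of auxiliaries than the five steps to 12; the carbonyl of A3 is C10, so C1 is an α‑carbon open to enolate oxygenation. Weak points: C10 must accept C9 and then become the ring‑fusion CH, so the trans fusion, the C8 and C9 oxygens and the C7 branch all remain, behind a ring closure that leaves C10 as an alcohol or alkene; allylation of the hindered aluminium enolate is delicate. Comparison: up to a cis‑4,5‑dimethyl ring A this road is superior in step economy. The chosen plan pays more at the start and sets against it that the bicyclic core with C9 oxidised is in hand after step 5 and that each later stereocentre is tied to a stereospecific event.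

Key step: step 5

Conventions and assumption: decalins lacking the C7 side chain are named as 11,12,13‑trinoreremophilanes (4,5‑dimethyldecalins), and 4β,5β‑dimethyl is implied from 15 on. The π‑facial preference of sulfoxide 5 toward dienone 6 is not known and is to be established on the first run; it is assumed that the (1R,4S) adduct 7 can be separated from its facial diastereomer.

## Route

Step 1
Reactants: 1 3,4‑dimethylanisole
Product: 4 2‑methoxy‑4,5‑dimethylphenol, via aryllithium 2 (not isolated), via dimethyl arylboronate 3 (not isolated)
Conditions: n‑BuLi, TMEDA, Et2O, 0 → 23 °C; B(OMe)3, −78 → 23 °C; then 30% H2O2, aq. NaOH, 0 °C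
Reagents that add atoms: hydrogen peroxide (OO)
Why: Directed ortho‑metalation: the methoxy group steers lithiation to the free ortho position C6 (C2 is flanked by the C3 methyl), and borylation–oxidation of the aryllithium turns C–Li into C–OH, a standard phenol synthesis.

Step 2
Reactants: 4 2‑methoxy‑4,5‑dimethylphenol; 5 enantiopure 4‑methylphenyl vinyl sulfoxide, of the appropriate hand for the (1R,4S) adduct
Product: 7 (1R,4S,7S)‑3,3‑dimethoxy‑5,6‑dimethyl‑7‑[(4‑methylphenyl)sulfinyl]bicyclo[2.2.2]oct‑5‑en‑2‑one (sulfinyl syn to the C5=C6 bridge), via dienone 6 (not isolated)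
Conditions: PhI(OAc)2, MeOH, 5 (5 equiv), 0 → 60 °C, slow addition of 4; chromatographic separation of the facial diastereomers
Reagents that add atoms: methanol (CO)
Why: Hypervalent‑iodine oxidation of a 2‑methoxyphenol in methanol gives the masked o‑benzoquinone 6 (oxidative dearomatisation), whose 3,4‑dimethyl pattern slows self‑dimerisation so that the vinyl sulfoxide can trap it in a Diels–Alder reaction. Regio‑ and endo/exo isomers converge in step 3, and the sulfinyl stereocentre makes the two π‑facial adducts separable diastereomers, which fixes the absolute configuration of the bridgeheads.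

Step 3
Reactants: 7 sulfinyl adduct
Product: 8 (1R,4S)‑3,3‑dimethoxy‑5,6‑dimethylbicyclo[2.2.2]oct‑5‑en‑2‑one
Conditions: Raney Ni (W‑2, deactivated in acetone), EtOH, 23 °C
Reagents that add atoms: none
Why: Raney‑nickel hydrogenolysis of the C–S bond (desulfurisation) makes the sulfoxide an ethylene equivalent; the tetrasubstituted alkene and the hindered, non‑enolisable ketone should survive the deactivated metal.

Step 4
Reactants: 8 bicyclic ketone; 9 vinylmagnesium bromide
Product: 10 (1R,2R,4S)‑3,3‑dimethoxy‑5,6‑dimethyl‑2‑vinylbicyclo[2.2.2]oct‑5‑en‑2‑ol (vinyl syn to the C5=C6 bridge)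
Conditions: THF, −78 → 0 °C; aq. NH4Cl
Reagents that add atoms: none
Why: Grignard 1,2‑addition to a non‑enolisable ketone; the nucleophile enters past the flat C5=C6 bridge and avoids the endo hydrogens of the ethano bridge, as is general for bicyclo[2.2.2]oct‑5‑en‑2‑ones, which places the vinyl group syn to the alkene and sets C2 as R.

Step 5
Reactants: 10 vinyl carbinol
Product: 12 cis‑fused 9,9‑dimethoxy‑11,12,13‑trinoreremophil‑3‑en‑8‑one (5β‑CH3, 10β‑H), via potassium enolate 11 (not isolated)
Conditions: KH, 18‑crown‑6, THF, 0 → 50 °C; aq. NH4Cl, −78 °C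
Reagents that add atoms: none
Why: Anionic oxy‑Cope rearrangement: KH deprotonates the carbinol, 18‑crown‑6 strips the counter‑ion, and the free alkoxide weakens the C8–C3 bond so that the [3,3] shift runs near ambient temperature; the closest known reaction type is the anionic oxy‑Cope rearrangement of 2‑vinylbicyclo[2.2.2]oct‑5‑en‑2‑ols made from masked o‑benzoquinone cycloadducts. The vinyl terminus C6 bonds to the methyl‑bearing alkene carbon C5 while C8–C3 breaks, so ring B (C5–C6–C7–C8–C9–C10) closes by a concerted sigmatropic reorganisation through the boat‑like transition state that the bicycle enforces, not by a polar cyclisation. C5 is created suprafacially on the face of the alkene bridge that carries the vinyl group and C10 is the untouched bridgehead, so C14 and H‑10 must come out cis and the absolute configuration is that of 10. The one selectivity the step needs, vinyl syn to the dimethylated bridge, was secured in step 4; the anti isomer cannot reach the alkene. Enolate 11 is regiodefined (C7=C8) and is protonated at C7 on cold quench, which creates no stereocentre. Bond formation at a fully substituted alkene carbon raises the barrier above that of the usual cases, so gentle warming is allowed for.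

Step 6
Reactants: 12 cis‑fused ketal ketone
Product: 14 9‑methoxy‑11,12,13‑trinoreremophila‑3,9(10)‑dien‑8‑one, via silyl dienol ether 13 (not isolated)
Conditions: TMSOTf, i‑Pr2NEt, CH2Cl2, −20 → 0 °C; then K2CO3 (cat.), MeOH, 0 °C
Reagents that add atoms: none
Why: Gassman‑type conversion of a dimethyl ketal into its methyl enol ether: the ketone is silylated toward C7 (its only enolisable side), the ketal ionises and loses the only available β‑hydrogen (H‑10), and methanolysis of the silyl enol ether returns the C8 ketone conjugated to the new C9=C10 bond, which makes C10 trigonal.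

Step 7
Reactants: 14 α‑methoxy dienone
Product: 15 9‑methoxy‑11,12,13‑trinoreremophil‑9(10)‑en‑8‑one (4β‑CH3)
Conditions: H2 (1 atm), 10% Pd/C, EtOAc, 23 °C
Reagents that add atoms: none
Why: Heterogeneous hydrogenation: the isolated trisubstituted C3=C4 bond is reduced while the tetrasubstituted donor–acceptor C9=C10 bond should remain; with C10 trigonal the angular methyl stands pseudoaxial on the β face next to C4 (as in Δ5‑steroids), so hydrogen arrives from the α face and C15 ends β, cis to C14.

Step 8
Reactants: 15 α‑methoxy enone
Product: 17 9,9‑dimethoxy‑11,12,13‑trinoreremophil‑1(10)‑en‑8‑one, via selenide 16 (not isolated)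
Conditions: PhSeCl, NaHCO3, MeOH–CH2Cl2, −40 → 0 °C; then 30% H2O2, pyridine, 0 → 23 °C
Reagents that add atoms: methanol (CO)
Why: Methoxyselenation of the enol ether (selenium at C10, methanol at the oxocarbenium carbon C9) regenerates the dimethyl ketal, and the tertiary selenoxide undergoes syn elimination at or below room temperature; C5 and C9 carry no hydrogen, so only the C1=C10 alkene can form.

Step 9
Reactants: 17 β,γ‑unsaturated ketal ketone
Product: 18 9,9‑dimethoxy‑11,12,13‑trinoreremophila‑1(10),7‑dien‑8‑yl trifluoromethanesulfonate
Conditions: KN(SiMe3)2, THF, −78 °C; PhNTf2, −78 → 0 °C; aq. NH4Cl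
Reagents that add atoms: N‑phenylbis(trifluoromethanesulfonimide) (O=S(=O)(N(c1ccccc1)S(=O)(=O)C(F)(F)F)C(F)(F)F)
Why: Enolate formation and O‑sulfonylation: C7 is the only enolisable position of 17, so the enol triflate is regiodefined; it stores the future C7=C8 alkene in a form electron‑poor enough to be ignored by borane.

Step 10
Reactants: 18 dienyl triflate
Product: 20 1α‑hydroxy‑9,9‑dimethoxy‑10αH‑11,12,13‑trinoreremophil‑7‑en‑8‑yl trifluoromethanesulfonate, via alkylborane 19 (not isolated)
Conditions: BH3·THF, THF, 0 → 23 °C; then aq. NaOH, 30% H2O2, 0 °C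
Reagents that add atoms: hydrogen peroxide (OO)
Why: Hydroboration–oxidation: boron adds to the less substituted C1 and hydride to C10, syn and from the α face, opposite the axial C14 methyl that flanks C10 and is 1,3‑diaxial to C1 (the Δ5‑steroid precedent, 5α‑H/6α‑OH); this sets the trans ring fusion and the 1α‑oxygen together, and the oxidation retains configuration.

Step 11
Reactants: 20 hydroxy triflate
Product: 21 9,9‑dimethoxy‑10αH‑11,12,13‑trinoreremophil‑7‑en‑1α‑ol
Conditions: Pd(OAc)2 (5 mol %), PPh3, HCO2H, n‑Bu3N, DMF, 60 °C
Reagents that add atoms: none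
Why: Palladium‑catalysed formate reduction of an enol triflate (oxidative addition to zerovalent palladium, formate exchange, decarboxylation, C–H reductive elimination) releases the C7=C8 alkene without touching the alcohol or the ketal.

Step 12
Reactants: 21 alkenol
Product: 22 7α,8α‑epoxy‑9,9‑dimethoxy‑10αH‑11,12,13‑trinoreremophilan‑1α‑ol
Conditions: mCPBA, NaHCO3, CH2Cl2, 0 °C
Reagents that add atoms: mCPBA (OOC(=O)c1cccc(Cl)c1)
Why: Prilezhaev epoxidation: the β face of C7=C8 is screened by the axial C14 methyl (1,3 to C7) and by the pseudoaxial methoxy group on C9, so oxygen should arrive from the α face; bicarbonate protects the ketal.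

Step 13
Reactants: 22 α‑epoxide
Product: 23 7β‑ethynyl‑9,9‑dimethoxy‑10αH‑11,12,13‑trinoreremophilane‑1α,8α‑diol
Conditions: LiC≡CH·H2NCH2CH2NH2, DMSO, 23 → 50 °C; aq. NH4Cl
Reagents that add atoms: lithium acetylide–ethylenediamine complex ([Li+].[C-]#C.NCCN)
Why: Epoxide opening by an acetylide under Fürst–Plattner control: in the trans‑decalin only attack at C7 from the β face gives the trans‑diaxial product (C8 is also neopentylic), which sets 7β‑C and 8α‑OH; the rod‑shaped ethynyl anion is chosen because the incoming group must pass between the axial C14 methyl and the C9 methoxy group.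

Step 14
Reactants: 23 alkynyl diol
Product: 25 9,9‑dimethoxy‑10αH‑eremophil‑11‑ene‑1α,8α‑diol, via alkenylalane 24 (not isolated)
Conditions: AlMe3, Cp2ZrCl2 (0.3 equiv), H2O (1 equiv), CH2Cl2, −20 → 0 °C; then H2O, aq. KNaC4H4O6
Reagents that add atoms: trimethylaluminium (C[Al](C)C)
Why: Negishi zirconium‑catalysed methylalumination of a terminal alkyne (syn addition, methyl to the internal carbon) followed by protonolysis of the alkenyl–aluminium bond converts ethynyl into isopropenyl; homopropargylic alkoxides are standard substrates, and the water‑accelerated low‑temperature variant keeps the Lewis‑acid exposure of the ketal short.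

Step 15
Reactants: 25 isopropenyl diol
Product: 26 1α‑acetoxy‑9,9‑dimethoxy‑10αH‑eremophil‑11‑en‑8α‑ol
Conditions: Ac2O (1.1 equiv), pyridine, DMAP (cat.), CH2Cl2, 0 °C
Reagents that add atoms: acetic anhydride (CC(=O)OC(C)=O)
Why: Selective acylation: the equatorial 1α‑OH reacts, while the axial 8α‑OH, wedged between the ketal carbon and the isopropenyl‑bearing C7, should remain.

Step 16
Reactants: 26 mono‑acetate
Product: 27 1α‑acetoxy‑8α‑angeloyloxy‑9,9‑dimethoxy‑10αH‑eremophil‑11‑ene
Conditions: LiN(SiMe3)2, THF, −78 °C; angelic anhydride, −78 → 0 °C; aq. NH4Cl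
Reagents that add atoms: angelic anhydride, (Z)‑2‑methylbut‑2‑enoic anhydride (C/C=C(/C)C(=O)OC(=O)/C(C)=C\C)
Why: Acylation of the lithium alkoxide of a hindered secondary alcohol with angelic anhydride at low temperature; no nucleophilic catalyst or heat is present to isomerise the (Z)‑alkene to the tiglate.

Step 17
Reactants: 27 ketal diester
Product: 28 1α‑acetoxy‑8α‑angeloyloxy‑10αH‑eremophil‑11‑en‑9‑one (target, CNP0138236.2)
Conditions: CF3CO2H–H2O–CH2Cl2 (1:1:8), 0 °C, short contact; aq. NaHCO3
Reagents that add atoms: water (O)
Why: Acid‑catalysed ketal hydrolysis; loss of the axial methoxy group relieves its 1,3‑diaxial contacts with C14 and the isopropenyl group, so ionisation should be fast enough at 0 °C to keep the acid exposure short and leave the trans C10–H, the β‑acetoxy ketone, the angelate and the isopropenyl group intact.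

## Compound list

1 | 3,4‑dimethylanisole | COc1ccc(C)c(C)c1 | starting material
2 | (2‑methoxy‑4,5‑dimethylphenyl)lithium | [Li]c1cc(C)c(C)cc1OC | intermediate (not isolated)
3 | dimethyl (2‑methoxy‑4,5‑dimethylphenyl)boronate | COB(OC)c1cc(C)c(C)cc1OC | intermediate (not isolated)
4 | 2‑methoxy‑4,5‑dimethylphenol | COc1cc(C)c(C)cc1O | intermediate
5 | 4‑methylphenyl vinyl sulfoxide (enantiopure; the structures of 5 and 7 do not show the hand at sulfur) | C=CS(=O)c1ccc(C)cc1 | starting material
6 | 6,6‑dimethoxy‑3,4‑dimethylcyclohexa‑2,4‑dien‑1‑one | COC1(OC)C=C(C)C(C)=CC1=O | intermediate (not isolated)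
7 | (1R,4S,7S)‑3,3‑dimethoxy‑5,6‑dimethyl‑7‑[(4‑methylphenyl)sulfinyl]bicyclo[2.2.2]oct‑5‑en‑2‑one | O=C1C(OC)(OC)[C@H]2C[C@H](S(=O)c3ccc(C)cc3)[C@@H]1C(C)=C2C | intermediate
8 | (1R,4S)‑3,3‑dimethoxy‑5,6‑dimethylbicyclo[2.2.2]oct‑5‑en‑2‑one | O=C1C(OC)(OC)[C@H]2CC[C@@H]1C(C)=C2C | intermediate
9 | vinylmagnesium bromide | C=C[Mg]Br | starting material
10 | (1R,2R,4S)‑3,3‑dimethoxy‑5,6‑dimethyl‑2‑vinylbicyclo[2.2.2]oct‑5‑en‑2‑ol, vinyl syn to C5=C6 | C=C[C@]1(O)C(OC)(OC)[C@H]2CC[C@@H]1C(C)=C2C | intermediate (key‑step precursor)
11 | potassium 9,9‑dimethoxy‑11,12,13‑trinoreremophila‑3,7‑dien‑8‑olate (10β‑H) | [K+].[O-]C1=CC[C@@]2(C)[C@@H](C1(OC)OC)CCC=C2C | intermediate (not isolated)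
12 | cis‑fused 9,9‑dimethoxy‑11,12,13‑trinoreremophil‑3‑en‑8‑one (5β‑CH3, 10β‑H) | C1C[C@@]2(C)[C@@H](C(OC)(OC)C1=O)CCC=C2C | intermediate (key‑step product)
13 | 9‑methoxy‑8‑(trimethylsilyloxy)‑11,12,13‑trinoreremophila‑3,7,9(10)‑triene | C[Si](C)(C)OC1=CC[C@]2(C)C(C)=CCCC2=C1OC | intermediate (not isolated)
14 | 9‑methoxy‑11,12,13‑trinoreremophila‑3,9(10)‑dien‑8‑one | COC1=C2CCC=C(C)[C@@]2(C)CCC1=O | intermediate
15 | 9‑methoxy‑11,12,13‑trinoreremophil‑9(10)‑en‑8‑one (4β‑CH3) | COC1=C2CCC[C@H](C)[C@@]2(C)CCC1=O | intermediate
16 | 9,9‑dimethoxy‑10α‑(phenylselanyl)‑11,12,13‑trinoreremophilan‑8‑one | O=C1C(OC)(OC)[C@]2([Se]c3ccccc3)CCC[C@H](C)[C@@]2(C)CC1 | intermediate (not isolated)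
17 | 9,9‑dimethoxy‑11,12,13‑trinoreremophil‑1(10)‑en‑8‑one | O=C1C(OC)(OC)C2=CCC[C@H](C)[C@@]2(C)CC1 | intermediate
18 | 9,9‑dimethoxy‑11,12,13‑trinoreremophila‑1(10),7‑dien‑8‑yl trifluoromethanesulfonate | C1=C(OS(=O)(=O)C(F)(F)F)C(OC)(OC)C2=CCC[C@H](C)[C@@]2(C)C1 | intermediate
19 | 1α‑boranyl‑9,9‑dimethoxy‑10αH‑11,12,13‑trinoreremophil‑7‑en‑8‑yl trifluoromethanesulfonate | C1=C(OS(=O)(=O)C(F)(F)F)C(OC)(OC)[C@@H]2[C@@H](B)CC[C@H](C)[C@@]2(C)C1 | intermediate (not isolated)
20 | 1α‑hydroxy‑9,9‑dimethoxy‑10αH‑11,12,13‑trinoreremophil‑7‑en‑8‑yl trifluoromethanesulfonate | C1=C(OS(=O)(=O)C(F)(F)F)C(OC)(OC)[C@@H]2[C@@H](O)CC[C@H](C)[C@@]2(C)C1 | intermediate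
21 | 9,9‑dimethoxy‑10αH‑11,12,13‑trinoreremophil‑7‑en‑1α‑ol | C1=CC(OC)(OC)[C@@H]2[C@@H](O)CC[C@H](C)[C@@]2(C)C1 | intermediate
22 | 7α,8α‑epoxy‑9,9‑dimethoxy‑10αH‑11,12,13‑trinoreremophilan‑1α‑ol | O1[C@@H]2C[C@@]3(C)[C@H](C(OC)(OC)[C@H]12)[C@@H](O)CC[C@@H]3C | intermediate
23 | 7β‑ethynyl‑9,9‑dimethoxy‑10αH‑11,12,13‑trinoreremophilane‑1α,8α‑diol | C#C[C@H]1C[C@@]2(C)[C@H](C(OC)(OC)[C@@H]1O)[C@@H](O)CC[C@@H]2C | intermediate
24 | (E)‑alkenyl(dimethyl)alane of 23, both hydroxyls as dimethylaluminium alkoxides | C[Al](C)/C=C(\C)[C@H]1C[C@@]2(C)[C@H](C(OC)(OC)[C@@H]1O[Al](C)C)[C@@H](O[Al](C)C)CC[C@@H]2C | intermediate (not isolated)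
25 | 9,9‑dimethoxy‑10αH‑eremophil‑11‑ene‑1α,8α‑diol (7β‑isopropenyl) | C=C(C)[C@H]1C[C@@]2(C)[C@H](C(OC)(OC)[C@@H]1O)[C@@H](O)CC[C@@H]2C | intermediate
26 | 1α‑acetoxy‑9,9‑dimethoxy‑10αH‑eremophil‑11‑en‑8α‑ol | C=C(C)[C@H]1C[C@@]2(C)[C@H](C(OC)(OC)[C@@H]1O)[C@@H](OC(C)=O)CC[C@@H]2C | intermediate
27 | 1α‑acetoxy‑8α‑angeloyloxy‑9,9‑dimethoxy‑10αH‑eremophil‑11‑ene | C=C(C)[C@H]1C[C@@]2(C)[C@H](C(OC)(OC)[C@@H]1OC(=O)/C(C)=C\C)[C@@H](OC(C)=O)CC[C@@H]2C | intermediate
28 | 1α‑acetoxy‑8α‑angeloyloxy‑10αH‑eremophil‑11‑en‑9‑one | C=C(C)[C@H]1C[C@@]2(C)[C@H](C(=O)[C@@H]1OC(=O)/C(C)=C\C)[C@@H](OC(C)=O)CC[C@@H]2C | target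

## Step count and least certain steps

Total: 17 steps. Longest linear sequence: 17 steps (fully linear from 1; 5 and 9 are bought).

**Step 5 (key step).** The new bond is made to a fully substituted alkene carbon, so the rearrangement may be slow; on heating, the alkoxide may fragment back toward ketone 8 or the enolate may equilibrate before the quench. Fallback: from 10, silylate the tertiary alcohol (Me3SiCl, imidazole) to trimethylsilyl ether F1, run the neutral thermal siloxy‑Cope rearrangement in a sealed tube near 200 °C to trimethylsilyl enol ether F2, and cleave it with K2CO3 in MeOH to return to 12.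

**Step 8.** Electrophilic capture at C10 may fail: the enol ether is conjugated to the C8 ketone and C10 lies between two fully substituted carbons, so selenenylation may be slow, and α‑selenenylation at C7 or simple acid‑mediated addition of methanol may take over. Fallback: from 15, reduce the ketone under Luche conditions (NaBH4, CeCl3·7H2O, MeOH) to allylic alcohol F3, whose isolated enol ether is more nucleophilic. Methoxyselenation then gives hydroxy selenide F4, oxidative elimination gives ketal alcohol F5, and Dess–Martin oxidation returns ketone 17.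

**Step 13.** The nucleophile may not reach C7 on the β face between two axial groups, and the strongly basic acetylide may instead isomerise the epoxide to an allylic alcohol. Fallback: from 22, use the Lewis‑acidic, non‑basic alkynylalane Et2AlC≡CSiMe3 in toluene (Fried‑type opening, aluminium activates the epoxide oxygen) to give silylalkynyl diol F6, and remove the silyl group with K2CO3 in MeOH to reach 23.

**Step 17.** Acid may enolise the product toward C10 (epimerisation to the more stable cis‑fused ketone) or hydrate or isomerise the isopropenyl group before the ester‑deactivated ketal has ionised. Fallback: change the order. From 26, hydrolyse the ketal while O8 is still a free hydroxyl and no angelate is at risk, giving hydroxy ketone F7. Then esterify under base‑lean Yamaguchi conditions (angelic acid, 2,4,6‑trichlorobenzoyl chloride, Et3N, toluene) to arrive at 28.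

**Step 10.** Hydroboration of an alkene whose C10 is flanked by two fully substituted carbons may be slow, and forcing conditions may let borane attack the ketal or the triflate or erode facial selectivity. Fallback: from 18, epoxidise C1=C10 from the α face with dimethyldioxirane to epoxy triflate F8. Open it reductively with Cp2TiCl (from Cp2TiCl2 and Zn) and 1,4‑cyclohexadiene: the oxygen stays on C1 and the tertiary C10 radical takes hydrogen from the α face, giving 20.

**Step 2.** The vinyl sulfoxide may be too sluggish to outrun dimerisation of 6, or its facial selectivity may be low. Fallback: from 4, run the same oxidation in the presence of phenyl vinyl sulfone to racemic sulfone adduct F9. Desulfonylate with Na(Hg) and Na2HPO4 in MeOH to the racemic ketone (8 and its enantiomer F10), and separate the enantiomers by preparative chromatography on a chiral stationary phase, re‑entering at 8.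

## Further compounds

F1 | step 5 | (1R,2R,4S)‑3,3‑dimethoxy‑5,6‑dimethyl‑2‑(trimethylsilyloxy)‑2‑vinylbicyclo[2.2.2]oct‑5‑ene | C=C[C@]1(O[Si](C)(C)C)C(OC)(OC)[C@H]2CC[C@@H]1C(C)=C2C
F2 | step 5 | cis‑fused 9,9‑dimethoxy‑8‑(trimethylsilyloxy)‑11,12,13‑trinoreremophila‑3,7‑diene | C[Si](C)(C)OC1=CC[C@@]2(C)[C@@H](C1(OC)OC)CCC=C2C
F3 | step 8 | 9‑methoxy‑11,12,13‑trinoreremophil‑9(10)‑en‑8β‑ol (C8 epimer of no consequence) | COC1=C2CCC[C@H](C)[C@@]2(C)CC[C@@H]1O
F4 | step 8 | 9,9‑dimethoxy‑10α‑(phenylselanyl)‑11,12,13‑trinoreremophilan‑8β‑ol | O[C@@H]1C(OC)(OC)[C@]2([Se]c3ccccc3)CCC[C@H](C)[C@@]2(C)CC1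
F5 | step 8 | 9,9‑dimethoxy‑11,12,13‑trinoreremophil‑1(10)‑en‑8β‑ol | O[C@@H]1C(OC)(OC)C2=CCC[C@H](C)[C@@]2(C)CC1
F6 | step 13 | 9,9‑dimethoxy‑7β‑[(trimethylsilyl)ethynyl]‑10αH‑11,12,13‑trinoreremophilane‑1α,8α‑diol | C[Si](C)(C)C#C[C@H]1C[C@@]2(C)[C@H](C(OC)(OC)[C@@H]1O)[C@@H](O)CC[C@@H]2C
F7 | step 17 | 1α‑acetoxy‑8α‑hydroxy‑10αH‑eremophil‑11‑en‑9‑one | C=C(C)[C@H]1C[C@@]2(C)[C@H](C(=O)[C@@H]1O)[C@@H](OC(C)=O)CC[C@@H]2C
F8 | step 10 | 1α,10α‑epoxy‑9,9‑dimethoxy‑11,12,13‑trinoreremophil‑7‑en‑8‑yl trifluoromethanesulfonate | C1=C(OS(=O)(=O)C(F)(F)F)C(OC)(OC)[C@@]23O[C@H]3CC[C@H](C)[C@@]2(C)C1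
F9 | step 2 | racemic 3,3‑dimethoxy‑5,6‑dimethyl‑7‑(phenylsulfonyl)bicyclo[2.2.2]oct‑5‑en‑2‑one, sulfonyl syn to C5=C6 (one enantiomer drawn) | O=C1C(OC)(OC)[C@H]2C[C@H](S(=O)(=O)c3ccccc3)[C@@H]1C(C)=C2C
F10 | step 2 | (1S,4R)‑3,3‑dimethoxy‑5,6‑dimethylbicyclo[2.2.2]oct‑5‑en‑2‑one | O=C1C(OC)(OC)[C@@H]2CC[C@H]1C(C)=C2C
A1 | alternative 1 | 2‑(2‑acetyl‑1,6‑dimethylcyclohexyl)acetaldehyde, ring methyls cis | O=CC[C@@]1(C)[C@H](C(C)=O)CCC[C@@H]1C
A2 | alternative 2 | 2‑[(tert‑butyldimethylsilyloxy)methyl]‑1,6‑dimethylcyclohex‑3‑ene‑1‑carbaldehyde, methyls cis | O=C[C@@]1(C)[C@@H](CO[Si](C)(C)C(C)(C)C)C=CC[C@@H]1C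
A3 | alternative 3 | 2‑allyl‑2,3‑dimethylcyclohexan‑1‑one, methyls cis | C=CC[C@@]1(C)C(=O)CCC[C@@H]1C
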